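**Retrosynthetic overview**
1. Feature: the five-membered lactone O1–C2–C3–C3a–C7a sits on a fully substituted benzene ring (C4 OMe, C5 acyl, C6/C7 OH). It is the pyranone ring of a 4-benzyl-3-hydroxycoumarin minus its carbonyl carbon. Coumarin C4/C4a/C5–C8/C8a map onto C3/C3a/C4–C7/C7a.
2. C3=CHPh (Z): dehydrogenation of the 3-benzyl lactone through selenide and selenoxide. The C6/C7 acetonide comes off last.
3. O1–C2: alkaline H2O2 cuts the lactone carbonyl carbon out of the 3-hydroxycoumarin, and acid closes the shortened acid on the C7a phenol.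
4. C5–acyl and C3a–C3: Friedel–Crafts acylation of the only free coumarin carbon, after a Pechmann condensation of symmetric 5-methoxypyrogallol with an α-acetoxy β-keto ester.
5. Ring order: benzene (bought; CHO exchanged for OMe), pyranone (step 6), temporary dioxolane (step 8), furanone in place of the pyranone (step 9).

Key step: step 9

Assumption: the target has no stereocentre, so "single enantiomer" is read as the single Z isomer of the C3 benzylidene bond (phenyl cis to C2=O). Chiral intermediates are racemic, with one enantiomer drawn.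
Coumarin numbering is used up to the key step and benzofuran-2(3H)-one numbering after it.

**Step 1**
Reactants: 1 3,4,5-trihydroxybenzaldehyde
Product: 2 3,4,5-tris(benzyloxy)benzaldehyde
Conditions: BnBr (3.5 equiv), K2CO3, DMF, 60 °C, N2
Reagents that add atoms: benzyl bromide, BrCc1ccccc1
Why: Williamson etherification of all three phenols, which masks the oxidation-prone pyrogallol for the peracid step and can be undone later by neutral hydrogenolysis.

**Step 2**
Reactants: 2 3,4,5-tris(benzyloxy)benzaldehyde
Product: 4 3,4,5-tris(benzyloxy)phenol, via aryl formate 3 (not isolated)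
Conditions: mCPBA, CH2Cl2, rt; then K2CO3 (cat.), MeOH, rt
Reagents that add atoms: mCPBA, O=C(OO)c1cccc(Cl)c1
Why: Baeyer–Villiger oxidation of an electron-rich benzaldehyde, in which the trialkoxyaryl group migrates to oxygen in preference to hydride, followed by base-catalysed methanolysis of the labile aryl formate.

**Step 3**
Reactants: 4 3,4,5-tris(benzyloxy)phenol
Product: 5 1,2,3-tris(benzyloxy)-5-methoxybenzene
Conditions: MeI, K2CO3, acetone, reflux
Reagents that add atoms: iodomethane, CI
Why: Williamson O-methylation of the only free phenol, which fixes the future C4 methoxy group before the other three oxygens are released.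

**Step 4**
Reactants: 5 1,2,3-tris(benzyloxy)-5-methoxybenzene
Product: 6 5-methoxybenzene-1,2,3-triol (5-methoxypyrogallol)
Conditions: H2 (1 atm), 10% Pd/C, EtOAc–MeOH, rt; filtered under Ar
Reagents that add atoms: none
Why: Catalytic hydrogenolysis cleaves the three benzylic C–O bonds and leaves the methyl ether, giving the symmetric, air-sensitive triol that is used at once under argon.

**Step 5**
Reactants: 7 ethyl 3-oxo-4-phenylbutanoate
Product: 8 ethyl 2-acetoxy-3-oxo-4-phenylbutanoate (racemic)
Conditions: Pb(OAc)4 (1.05 equiv), benzene, 25–40 °C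
Reagents that add atoms: lead tetraacetate, CC(=O)O[Pb](OC(C)=O)(OC(C)=O)OC(C)=O
Why: Lead(IV) α-acetoxylation of a β-keto ester, which goes through the chelated C2=C3 enol and so places the acetoxy group on C2 between the two carbonyl groups and not on the benzylic C4.

**Step 6**
Reactants: 6 5-methoxybenzene-1,2,3-triol; 8 ethyl 2-acetoxy-3-oxo-4-phenylbutanoate
Product: 10 4-benzyl-3,7,8-trihydroxy-5-methoxycoumarin, via 3-acetoxycoumarin 9 (not isolated)
Conditions: MeSO3H, 0 °C → rt, Ar; ice–water; then 3 M HCl, dioxane–H2O, 70 °C, Ar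
Reagents that add atoms: none
Why: Pechmann condensation with an α-substituted β-keto ester: the ring carbon ortho to OH and OMe and para to the third OH attacks the protonated benzyl ketone, dehydration and lactonisation on the adjacent OH follow, the two free carbons of 6 are related by symmetry so that only one coumarin can form, and aqueous acid then hydrolyses the enol acetate so that no foreign acyl donor is carried into step 7.

**Step 7**
Reactants: 10 4-benzyl-3,7,8-trihydroxy-5-methoxycoumarin; 11 3-phenylpropanoic acid
Product: 12 4-benzyl-3,7,8-trihydroxy-5-methoxy-6-(3-phenylpropanoyl)coumarin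
Conditions: BF3·OEt2 (neat), 80 °C, Ar; then 1 M HCl, THF–H2O, 50 °C
Reagents that add atoms: none
Why: Friedel–Crafts (Nencki-type) acylation with the acid activated by BF3: C6 is the only unsubstituted ring carbon, lies ortho to 5-OMe and 7-OH, para to O1 and meta to the electron-poor C4a substituent, the ketone is trapped as its 7-O/C=O boron chelate, which stops further reaction and spares the 5-OMe group, and BF3 is too weak to turn the acid into 1-indanone.

**Step 8**
Reactants: 12 4-benzyl-3,7,8-trihydroxy-5-methoxy-6-(3-phenylpropanoyl)coumarin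
Product: 13 4-benzyl-3-hydroxy-5-methoxy-6-(3-phenylpropanoyl)coumarin 7,8-acetonide
Conditions: Me2C(OMe)2, TsOH·H2O (cat.), toluene, reflux through 4 Å sieves, Ar
Reagents that add atoms: 2,2-dimethoxypropane, COC(C)(C)OC
Why: Acid-catalysed transketalisation: only the 7,8-catechol can close a five-membered 1,3-benzodioxole, a mixed ketal on the enolic 3-OH reverts on aqueous work-up, and continuous removal of methanol drives the unfavourable catechol equilibrium and keeps the enol from being etherified.

**Step 9**
Reactants: 13 4-benzyl-3-hydroxy-5-methoxy-6-(3-phenylpropanoyl)coumarin 7,8-acetonide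
Product: 16 (±)-3-benzyl-4-methoxy-5-(3-phenylpropanoyl)benzofuran-2(3H)-one 6,7-acetonide, via alpha-keto acid 14 (not isolated), via arylacetic acid 15 (not isolated)
Conditions: 1 M NaOH (6 equiv), THF–H2O, degassed, 0 °C → rt; 30% H2O2 (1.2 equiv), 0 °C; Na2SO3; 2 M HCl to pH 1; then TsOH (cat.), toluene, 80 °C
Reagents that add atoms: sodium hydroxide, [Na+].[OH-] (oxygen of the opened carboxyl group in 14); hydrogen peroxide, OO (one oxygen of the new carboxyl group in 15 and, statistically, the C2 carbonyl oxygen of 16)
Why: Hydroxide opens the enol lactone of 13, the freed enolate takes up a proton at the former coumarin C4 to give α-keto acid 14, hydroperoxide adds to its keto carbon (former C3), and the adduct fragments with loss of the old lactone carbonyl (former C2) as carbonate, so that former C3 becomes the carboxyl carbon of 15 and later C2 of the furanone. The closest known reaction is the alkaline-peroxide degradation of 3-hydroxycoumarins and arylpyruvic acids to o-hydroxyarylacetic acids, an oxidative decarboxylation of an α-keto acid. In acid the C7a phenol adds to the new carboxyl group and water leaves (5-exo-trig), which forms O1–C2 and the five-membered lactone; the other ortho oxygen is the C4 methyl ether, so only one lactone can form. C3 arises by unselective protonation, is racemic and enolisable, and needs no control because step 11 turns it into an sp2 carbon. The selectivity needed is α-keto acid over aryl ketone, and it is not trivial, because ring opening sets free a phenoxide at C7a that stands para to the C5 ketone, so that a Dakin-type aryl migration is open in principle. It should be held back because this ketone lies between the C4 methoxy group and a ketal oxygen, which blocks the tetrahedral peroxide adduct, and is drained of electrophilicity by the para phenoxide, whereas the α-keto carboxylate is far more electrophilic; for that reason peroxide is kept near one equivalent at 0 °C and is destroyed with sulfite before acid is added, and the ketal keeps the C6 and C7 oxygens from serving as ortho-hydroxy triggers or as a quinone source.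

**Step 10**
Reactants: 16 (±)-3-benzyl-4-methoxy-5-(3-phenylpropanoyl)benzofuran-2(3H)-one 6,7-acetonide
Product: 18 (±)-3-benzyl-3-(phenylselanyl)-4-methoxy-5-(3-phenylpropanoyl)benzofuran-2(3H)-one 6,7-acetonide, via lithium enolate 17 (not isolated)
Conditions: LiHMDS (1.05 equiv), THF, −78 → −30 °C, Ar; PhSeBr, −78 °C
Reagents that add atoms: phenylselanyl bromide, Br[Se]c1ccccc1; lithium hexamethyldisilazide, [Li+].C[Si](C)(C)[N-][Si](C)(C)C (lithium of 17 only)
Why: α-Selenenylation of a lactone enolate: C3–H gives an aromatic 2-oxidobenzofuran and is many pK units more acidic than the CH2 next to the aryl ketone, so one equivalent of base after equilibration ionises C3 alone, the soft selenium electrophile bonds to carbon, and the new quaternary centre is racemic and is destroyed in step 11.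

**Step 11**
Reactants: 18 (±)-3-benzyl-3-(phenylselanyl) lactone acetonide
Product: 20 (Z)-3-benzylidene-4-methoxy-5-(3-phenylpropanoyl)benzofuran-2(3H)-one 6,7-acetonide, via selenoxide 19 (not isolated)
Conditions: mCPBA (1.05 equiv), CH2Cl2, −78 °C → rt
Reagents that add atoms: mCPBA, O=C(OO)c1cccc(Cl)c1 (its oxygen is held only by 19 and leaves again with selenium)
Why: Selenoxide syn-elimination: the only β-hydrogens are those of the benzyl CH2 because C3a is aromatic, so the double bond must become exocyclic, and the transition state that turns the phenyl group away from the C4 methoxy group and toward the lactone carbonyl is the less crowded one and gives the Z alkene, which is also the more stable isomer, so that any E alkene can be equilibrated to it (cat. I2, daylight).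

**Step 12**
Reactants: 20 (Z)-3-benzylidene lactone acetonide
Product: 21 target
Conditions: CF3CO2H–H2O 9:1, rt → 40 °C, Ar
Reagents that add atoms: none
Why: Acid-catalysed hydrolysis of the catechol ketal, in which the aryl lactone stays closed, the methyl ether and the ketone are inert, and the geometry cannot erode because Z is the thermodynamic isomer (an E phenyl group would clash with the C4 methoxy group).

**Compound list**
1 | 3,4,5-trihydroxybenzaldehyde | O=Cc1cc(O)c(O)c(O)c1 | starting material
2 | 3,4,5-tris(benzyloxy)benzaldehyde | O=Cc1cc(OCc2ccccc2)c(OCc2ccccc2)c(OCc2ccccc2)c1 | intermediate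
3 | 3,4,5-tris(benzyloxy)phenyl formate (not isolated) | O=COc1cc(OCc2ccccc2)c(OCc2ccccc2)c(OCc2ccccc2)c1 | intermediate
4 | 3,4,5-tris(benzyloxy)phenol | Oc1cc(OCc2ccccc2)c(OCc2ccccc2)c(OCc2ccccc2)c1 | intermediate
5 | 1,2,3-tris(benzyloxy)-5-methoxybenzene | COc1cc(OCc2ccccc2)c(OCc2ccccc2)c(OCc2ccccc2)c1 | intermediate
6 | 5-methoxybenzene-1,2,3-triol | COc1cc(O)c(O)c(O)c1 | intermediate
7 | ethyl 3-oxo-4-phenylbutanoate | CCOC(=O)CC(=O)Cc1ccccc1 | starting material
8 | ethyl 2-acetoxy-3-oxo-4-phenylbutanoate (racemic, labile, one enantiomer drawn) | CCOC(=O)[C@@H](OC(C)=O)C(=O)Cc1ccccc1 | intermediate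
9 | 3-acetoxy-4-benzyl-7,8-dihydroxy-5-methoxycoumarin (not isolated) | COc1cc(O)c(O)c2OC(=O)C(OC(C)=O)=C(Cc3ccccc3)c12 | intermediate
10 | 4-benzyl-3,7,8-trihydroxy-5-methoxycoumarin | COc1cc(O)c(O)c2OC(=O)C(O)=C(Cc3ccccc3)c12 | intermediate
11 | 3-phenylpropanoic acid | O=C(O)CCc1ccccc1 | starting material
12 | 4-benzyl-3,7,8-trihydroxy-5-methoxy-6-(3-phenylpropanoyl)coumarin | COc1c(C(=O)CCc2ccccc2)c(O)c(O)c2OC(=O)C(O)=C(Cc3ccccc3)c12 | intermediate
13 | 4-benzyl-3-hydroxy-5-methoxy-6-(3-phenylpropanoyl)coumarin 7,8-acetonide | COc1c(C(=O)CCc2ccccc2)c2OC(C)(C)Oc2c2OC(=O)C(O)=C(Cc3ccccc3)c12 | intermediate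
14 | (±)-3-[4-hydroxy-6-methoxy-2,2-dimethyl-7-(3-phenylpropanoyl)-1,3-benzodioxol-5-yl]-2-oxo-4-phenylbutanoic acid (not isolated, one enantiomer drawn) | COc1c(C(=O)CCc2ccccc2)c2OC(C)(C)Oc2c(O)c1[C@H](Cc1ccccc1)C(=O)C(=O)O | intermediate
15 | (±)-2-[4-hydroxy-6-methoxy-2,2-dimethyl-7-(3-phenylpropanoyl)-1,3-benzodioxol-5-yl]-3-phenylpropanoic acid (not isolated, one enantiomer drawn) | COc1c(C(=O)CCc2ccccc2)c2OC(C)(C)Oc2c(O)c1[C@H](Cc1ccccc1)C(=O)O | intermediate
16 | (±)-3-benzyl-4-methoxy-5-(3-phenylpropanoyl)benzofuran-2(3H)-one 6,7-acetonide (one enantiomer drawn) | COc1c(C(=O)CCc2ccccc2)c2OC(C)(C)Oc2c2OC(=O)[C@@H](Cc3ccccc3)c12 | intermediate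
17 | lithium 2-oxidobenzofuran (enolate of 16, not isolated) | [Li+].COc1c(C(=O)CCc2ccccc2)c2OC(C)(C)Oc2c2oc([O-])c(Cc3ccccc3)c12 | intermediate
18 | (±)-3-benzyl-3-(phenylselanyl)-4-methoxy-5-(3-phenylpropanoyl)benzofuran-2(3H)-one 6,7-acetonide (one enantiomer drawn) | COc1c(C(=O)CCc2ccccc2)c2OC(C)(C)Oc2c2OC(=O)[C@@]([Se]c3ccccc3)(Cc3ccccc3)c12 | intermediate
19 | selenoxide of 18 (not isolated, racemic at C3, mixture at Se) | COc1c(C(=O)CCc2ccccc2)c2OC(C)(C)Oc2c2OC(=O)[C@@]([Se](=O)c3ccccc3)(Cc3ccccc3)c12 | intermediate
20 | (Z)-3-benzylidene-4-methoxy-5-(3-phenylpropanoyl)benzofuran-2(3H)-one 6,7-acetonide | COc1c(C(=O)CCc2ccccc2)c2OC(C)(C)Oc2c2c1/C(=C/c1ccccc1)C(=O)O2 | intermediate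
21 | (Z)-3-benzylidene-6,7-dihydroxy-4-methoxy-5-(3-phenylpropanoyl)benzofuran-2(3H)-one | COc1c(C(=O)CCc2ccccc2)c(O)c(O)c2c1/C(=C/c1ccccc1)C(=O)O2 | target

**Step count**
Total steps: 12. Longest linear sequence: 11 (steps 1–4 and 6–12; step 5 is the side branch).

**The three steps most likely to fail**

Step 9. After ring opening, hydroperoxide may also add to the aryl ketone. Its para phenoxide can then drive aryl migration and loss of the side chain. The electron-rich phenoxide may also be over-oxidised while the hindered keto acid reacts slowly. The fallback takes the ketone out of the oxidation by inverting acylation and contraction, and it sets out from 10.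
- Ketalisation as in step 8 should give 4-benzyl-3-hydroxy-5-methoxycoumarin 7,8-acetonide F1.
- The same hydroxide, peroxide and acid sequence should lead through the α-keto acid F2 and the arylacetic acid F3 to (±)-3-benzyl-4-methoxybenzofuran-2(3H)-one 6,7-acetonide F4. This substrate has no ketone that could enter a Dakin-type path.
- Its only free ring carbon, C5, is then acylated with 3-phenylpropanoic trifluoroacetic anhydride F5. This anhydride is made in the flask from 11 and (CF3CO)2O (cat. H3PO4, CH2Cl2, 0 °C → rt). It is a metal-free Friedel–Crafts acylation under which the ketal should last.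
- The route is rejoined at 16.

Step 6. Acid may strip the acyloxy group from 8 before the C–C bond forms. The crowded ketone may also react so slowly that the air-sensitive triol decomposes. The fallback carries chlorine instead of oxygen at C3 through all acidic steps and exchanges it at the end, and it sets out from 7.
- SO2Cl2 (CH2Cl2, 0 °C) gives ethyl 2-chloro-3-oxo-4-phenylbutanoate F6.
- Its Pechmann condensation with 6 (MeSO3H) belongs to the well-tried 3-chlorocoumarin series and should give 4-benzyl-3-chloro-7,8-dihydroxy-5-methoxycoumarin F7.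
- Acylation as in step 7 gives the 6-(3-phenylpropanoyl)-3-chlorocoumarin F8, and ketalisation as in step 8 gives its 7,8-acetonide F9.
- Miyaura borylation (B2pin2, Pd2(dba)3/XPhos, KOAc, dioxane, 90 °C) gives the 3-pinacolboronate F10.
- NaBO3·4H2O (THF–H2O, rt) oxidises C–B to C–OH, and the route is rejoined at 13.

Step 7. Substitution at the crowded C6 of the coumarin may stall at O-acylation, and long heating with BF3 may cleave the 5-methyl ether. The fallback acylates before the coumarin is built, and it sets out from 6.
- With 11 in BF3·OEt2 (80 °C) the much more nucleophilic triol should give 1-(2,3,4-trihydroxy-6-methoxyphenyl)-3-phenylpropan-1-one F11. Either free carbon gives the same ketone.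
- Pechmann condensation with 8 then finds one ring carbon and one adjacent OH, and should give 3-acetoxy-4-benzyl-7,8-dihydroxy-5-methoxy-6-(3-phenylpropanoyl)coumarin F12.
- F12 is hydrolysed with aqueous HCl as in step 6, and the route is rejoined at 12.

**Further compounds**
F1 | step 9 | 4-benzyl-3-hydroxy-5-methoxycoumarin 7,8-acetonide | COc1cc2OC(C)(C)Oc2c2OC(=O)C(O)=C(Cc3ccccc3)c12
F2 | step 9 | (±)-3-(4-hydroxy-6-methoxy-2,2-dimethyl-1,3-benzodioxol-5-yl)-2-oxo-4-phenylbutanoic acid | COc1cc2OC(C)(C)Oc2c(O)c1[C@H](Cc1ccccc1)C(=O)C(=O)O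
F3 | step 9 | (±)-2-(4-hydroxy-6-methoxy-2,2-dimethyl-1,3-benzodioxol-5-yl)-3-phenylpropanoic acid | COc1cc2OC(C)(C)Oc2c(O)c1[C@H](Cc1ccccc1)C(=O)O
F4 | step 9 | (±)-3-benzyl-4-methoxybenzofuran-2(3H)-one 6,7-acetonide | COc1cc2OC(C)(C)Oc2c2OC(=O)[C@@H](Cc3ccccc3)c12
F5 | step 9 | 3-phenylpropanoic trifluoroacetic anhydride | O=C(CCc1ccccc1)OC(=O)C(F)(F)F
F6 | step 6 | ethyl 2-chloro-3-oxo-4-phenylbutanoate (racemic, one enantiomer drawn) | CCOC(=O)[C@@H](Cl)C(=O)Cc1ccccc1
F7 | step 6 | 4-benzyl-3-chloro-7,8-dihydroxy-5-methoxycoumarin | COc1cc(O)c(O)c2OC(=O)C(Cl)=C(Cc3ccccc3)c12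
F8 | step 6 | 4-benzyl-3-chloro-7,8-dihydroxy-5-methoxy-6-(3-phenylpropanoyl)coumarin | COc1c(C(=O)CCc2ccccc2)c(O)c(O)c2OC(=O)C(Cl)=C(Cc3ccccc3)c12
F9 | step 6 | 4-benzyl-3-chloro-5-methoxy-6-(3-phenylpropanoyl)coumarin 7,8-acetonide | COc1c(C(=O)CCc2ccccc2)c2OC(C)(C)Oc2c2OC(=O)C(Cl)=C(Cc3ccccc3)c12
F10 | step 6 | 4-benzyl-5-methoxy-6-(3-phenylpropanoyl)-3-(pinacolatoboryl)coumarin 7,8-acetonide | COc1c(C(=O)CCc2ccccc2)c2OC(C)(C)Oc2c2OC(=O)C(B3OC(C)(C)C(C)(C)O3)=C(Cc3ccccc3)c12
F11 | step 7 | 1-(2,3,4-trihydroxy-6-methoxyphenyl)-3-phenylpropan-1-one | COc1cc(O)c(O)c(O)c1C(=O)CCc1ccccc1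
F12 | step 7 | 3-acetoxy-4-benzyl-7,8-dihydroxy-5-methoxy-6-(3-phenylpropanoyl)coumarin | COc1c(C(=O)CCc2ccccc2)c(O)c(O)c2OC(=O)C(OC(C)=O)=C(Cc3ccccc3)c12
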